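**Retrosynthetic overview**

- The strategy rests on ring A being a 2-acylphloroglucinol: oxygens on C5, C7 and C8a alternate around the ring and C4a carries the C4 ketone, the pattern of a folded tetraketide. The C4a–C8a bond is therefore cut (Claisen) to a linear 3,5,7-triketo ester, stored as dioxinone 20.
- 20 comes from aldol addition of the dianion of acetonyl-dioxinone 17 to (S)-aldehyde 14, then oxidation. C4 enters at the aldehyde level so that C3–H never sits in an acyl donor under strong base.
- C3 is set by auxiliary-controlled silyloxymethylation of arylacetyl imide 10. The arylacetic acid comes from bromochromene 4 by Pd-catalysed α-arylation, and 4 from 4-bromo-3-methoxyphenol and 3-methyl-2-butenal.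
- Ring order: pyran of ring B (step 1), carbocycle A (step 11), pyranone C by O1–C2 Mitsunobu closure (step 13), then 7-O-methylation (step 14).

Key step: step 11

Remark: 4-bromo-3-methoxyphenol, i-Pr3SiOCH2Cl and a THF solution of BrZnCH2CO2Et are taken as purchased; in the step names Ar stands for 7-methoxy-2,2-dimethyl-2H-chromen-6-yl.

**Route**

Step 1
Reactants: 1 4-bromo-3-methoxyphenol; 2 3-methyl-2-butenal
Product: 4 6-bromo-7-methoxy-2,2-dimethyl-2H-chromene, via ortho-quinone methide 3 (not isolated)
Conditions: PhB(OH)2 (1 equiv), AcOH, PhMe, reflux, Dean–Stark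
Reagents that add atoms: none
Why: Phenylboronic acid should template the ortho-selective condensation of the phenol with the enal to ortho-quinone methide 3, which closes the pyran of ring B by oxa-6π-electrocyclisation (boronic-acid-mediated chromenylation), and C–C bond formation at the free ortho position para to the methoxy group is the regiochemistry established for 3-alkoxyphenols.

Step 2
Reactants: 4 6-bromo-7-methoxy-2,2-dimethyl-2H-chromene
Product: 5 ethyl 2-Ar-acetate
Conditions: BrZnCH2CO2Et (1.5 equiv, THF solution), Pd2(dba)3 (2.5 mol %), XPhos (10 mol %), THF, 65 °C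
Reagents that add atoms: ethyl (bromozincio)acetate, CCOC(=O)C[Zn]Br
Why: Cross-coupling of the preformed Reformatsky reagent (Negishi-type α-arylation of a zinc ester enolate on zerovalent palladium with a bulky biarylphosphine) proceeds under neutral conditions on electron-rich ortho-alkoxy aryl bromides and should leave the chromene olefin untouched.

Step 3
Reactants: 5 ethyl 2-Ar-acetate
Product: 7 2-Ar-acetic acid, via lithium carboxylate 6 (not isolated)
Conditions: LiOH·H2O, THF/MeOH/H2O, rt; then 1 M HCl to pH 4, 0 °C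
Reagents that add atoms: lithium hydroxide, [Li+].[OH-]
Why: Plain ester saponification, with the cold acidification stopped at pH 4 so that the acid-labile electron-rich chromene is not exposed to strong acid.

Step 4
Reactants: 7 2-Ar-acetic acid; 8 (R)-4-benzyl-2-oxazolidinone
Product: 10 (R)-4-benzyl-3-(2-Ar-acetyl)oxazolidin-2-one, via mixed pivalic anhydride 9 (not isolated)
Conditions: t-BuCOCl, Et3N, THF, −20 °C; then 8, LiCl, −20 °C → rt
Reagents that add atoms: none
Why: The mixed pivalic anhydride 9 is attacked at the less hindered arylacetyl carbonyl by the oxazolidinone under LiCl/Et3N activation, the standard one-pot N-acylation of the Evans auxiliary.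

Step 5
Reactants: 10 (R)-4-benzyl-3-(2-Ar-acetyl)oxazolidin-2-one
Product: 12 (R)-4-benzyl-3-[(S)-2-Ar-3-(triisopropylsilyloxy)propanoyl]oxazolidin-2-one, via sodium Z-enolate 11 (not isolated)
Conditions: NaN(SiMe3)2, THF, −78 °C; then i-Pr3SiOCH2Cl, Bu4NI (cat.), −78 → −40 °C
Reagents that add atoms: (triisopropylsiloxy)methyl chloride, CC(C)[Si](OCCl)(C(C)C)C(C)C
Why: Evans asymmetric alkylation: the sodium-chelated Z-enolate 11 should be C-alkylated by the chloromethyl silyl ether on the face opposite the C4 benzyl group, which with the (R)-auxiliary sets the new centre (the later C3) as S and delivers the C2 oxygen already silyl-protected, while a base-only protocol keeps the acid-labile chromene away from TiCl4.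

Step 6
Reactants: 12 (R)-4-benzyl-3-[(S)-2-Ar-3-(triisopropylsilyloxy)propanoyl]oxazolidin-2-one
Product: 13 (R)-2-Ar-3-(triisopropylsilyloxy)propan-1-ol
Conditions: LiBH4, MeOH (1 equiv), Et2O, 0 °C
Reagents that add atoms: none
Why: Reductive removal of the auxiliary with LiBH4 (imide reduction at the exocyclic carbonyl) should give the primary alcohol without touching the stereocentre or the silyl ether, the descriptor changing to R only because the CIP priorities change.

Step 7
Reactants: 13 (R)-2-Ar-3-(triisopropylsilyloxy)propan-1-ol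
Product: 14 (S)-2-Ar-3-(triisopropylsilyloxy)propanal
Conditions: Dess–Martin periodinane, NaHCO3, CH2Cl2, 0 °C; crude product used at once
Reagents that add atoms: none
Why: Dess–Martin oxidation under bicarbonate buffering is essentially neutral and fast at 0 °C, so the enolisable α-aryl aldehyde should form without loss of configuration provided it is taken on at once without chromatography.

Step 8
Reactants: 15 2,2,6-trimethyl-4H-1,3-dioxin-4-one
Product: 17 2,2-dimethyl-6-(2-oxopropyl)-4H-1,3-dioxin-4-one, via lithium dienolate 16 (not isolated)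
Conditions: LiN(SiMe3)2, THF, −78 °C; then AcCl (0.5 equiv), −78 °C
Reagents that add atoms: acetyl chloride, CC(Cl)=O
Why: The lithium dienolate 16 is acylated at its γ-carbon (vinylogous Claisen condensation), the excess dienolate serving to deprotonate the more acidic keto-dioxinone as it forms.

Step 9
Reactants: 17 2,2-dimethyl-6-(2-oxopropyl)-4H-1,3-dioxin-4-one; 14 (S)-2-Ar-3-(triisopropylsilyloxy)propanal
Product: 19 6-[(5S)-5-Ar-4-hydroxy-2-oxo-6-(triisopropylsilyloxy)hexyl]-2,2-dimethyl-4H-1,3-dioxin-4-one (both C4 carbinol epimers), via dilithium dianion 18 (not isolated)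
Conditions: 17 (1.5 equiv), LiN(i-Pr)2 (3.2 equiv), THF, −78 °C; then 14, −78 °C; sat. aq. NH4Cl at −78 °C
Reagents that add atoms: none
Why: The terminal carbanion of dianion 18 should add to the aldehyde at −78 °C much faster than it can deprotonate it (dianion aldol addition), so C3 stays intact, and the new carbinol centre is of no consequence because it is oxidised in the next step.

Step 10
Reactants: 19 6-[(5S)-5-Ar-4-hydroxy-2-oxo-6-(triisopropylsilyloxy)hexyl]-2,2-dimethyl-4H-1,3-dioxin-4-one
Product: 20 6-[(5S)-5-Ar-2,4-dioxo-6-(triisopropylsilyloxy)hexyl]-2,2-dimethyl-4H-1,3-dioxin-4-one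
Conditions: Dess–Martin periodinane (1.3 equiv), NaHCO3, CH2Cl2, 0 °C → rt
Reagents that add atoms: none
Why: Dess–Martin oxidation of the β-hydroxy ketone should give the 1,3-diketone, which rests as its enol within the dicarbonyl unit and so does not enolise towards C3.

Step 11
Reactants: 20 6-[(5S)-5-Ar-2,4-dioxo-6-(triisopropylsilyloxy)hexyl]-2,2-dimethyl-4H-1,3-dioxin-4-one
Product: 23 (S)-2-Ar-3-(triisopropylsilyloxy)-1-(2,4,6-trihydroxyphenyl)propan-1-one, via acylketene 21 (not isolated), via triketo methyl ester 22 (not isolated)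
Conditions: PhMe/MeOH (10:1), 110 °C, sealed tube; concentrate; then Mg(OMe)2 (5 equiv), MeOH, 0 °C → rt; cold 0.5 M HCl to pH 5
Reagents that add atoms: none
Why: Thermal retro-[4+2] cleavage of the dioxinone expels acetone and gives acylketene 21, which methanol traps as the 3,5,7-triketo ester 22. Mg(OMe)2 should then turn 22 into its chelated bis(β-diketonate) of divalent magnesium (deprotonated at C6 and C4a), in which the three ketones are masked as enolates and the ester carbonyl C8a, insulated by the C8 methylene, is the only electrophile left; C4a attacks it, methoxide leaves and the cyclohexanetrione tautomerises to the phloroglucinol. The closest known reaction type is the biomimetic Claisen (Dieckmann-type) cyclisation of 3,5,7-triketo esters to acylphloroglucinols with methanolic magnesium methoxide. Ring A closes in the 6-exo-trig mode, by attack of C4a on the exocyclic ester C=O (the alternative attack of C6 would give a four-membered ring). No stereocentre is formed, and the S centre at C3 should survive because the charge of the polyanion sits on C6 and C4a and afterwards on the phenoxides, which leaves C3–H the least acidic position, and because the basic stage is kept short and cold. The selectivity needed is Claisen folding (C4a onto C8a) over aldol folding (C8 onto the C4 ketone), and it is secured by complete enolate formation with a chelating metal in non-aqueous medium and by the branched, ortho-substituted aryl-bearing carbon that shields the C4 ketone.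

Step 12
Reactants: 23 (S)-2-Ar-3-(triisopropylsilyloxy)-1-(2,4,6-trihydroxyphenyl)propan-1-one
Product: 24 (S)-2-Ar-3-hydroxy-1-(2,4,6-trihydroxyphenyl)propan-1-one
Conditions: Bu4NF, AcOH (1:1), THF, 0 °C → rt
Reagents that add atoms: none
Why: Fluoride cleaves the primary silyl ether, and buffering with acetic acid keeps the medium non-basic so that neither retro-aldol loss of formaldehyde nor enolisation at C3 should intervene.

Step 13
Reactants: 24 (S)-2-Ar-3-hydroxy-1-(2,4,6-trihydroxyphenyl)propan-1-one
Product: 26 (S)-3-Ar-5,7-dihydroxychroman-4-one, via oxyphosphonium zwitterion 25 (not isolated)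
Conditions: PPh3, DIAD, THF (0.01 M), 0 °C → rt
Reagents that add atoms: none
Why: Intramolecular Mitsunobu etherification: the primary hydroxyl is activated as oxyphosphonium 25 and displaced by either of the two equivalent ortho phenoxides in a 6-exo-tet closure of ring C (O1–C2 bond), the C3 stereocentre being adjacent to but not part of the reacting carbon, with high dilution suppressing intermolecular alkylation of the para hydroxyl.

Step 14
Reactants: 26 (S)-3-Ar-5,7-dihydroxychroman-4-one
Product: 27 (S)-5-hydroxy-7-methoxy-3-(7-methoxy-2,2-dimethyl-2H-chromen-6-yl)chroman-4-one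
Conditions: Me3SiCHN2 (1.5 equiv), MeOH/PhMe (1:4), 0 °C → rt
Reagents that add atoms: trimethylsilyldiazomethane, C[Si](C)(C)C=[N+]=[N-]
Why: Of the two phenols only the 7-hydroxyl is free and acidic (vinylogous acid para to the carbonyl), the 5-hydroxyl being locked in a hydrogen bond to C4=O, so base-free diazoalkane O-methylation (Me3SiCHN2 releasing diazomethane in methanol) should be site-selective and leave C3 untouched.

**Compound list**

1 | 4-bromo-3-methoxyphenol | COc1cc(O)ccc1Br | starting material
2 | 3-methyl-2-butenal | CC(C)=CC=O | starting material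
3 | 4-bromo-3-methoxy-6-(3-methylbut-2-enylidene)cyclohexa-2,4-dienone (ortho-quinone methide, formed in the flask) | O=C1C=C(OC)C(Br)=CC1=CC=C(C)C | intermediate
4 | 6-bromo-7-methoxy-2,2-dimethyl-2H-chromene | COc1cc2OC(C)(C)C=Cc2cc1Br | intermediate
5 | ethyl 2-(7-methoxy-2,2-dimethyl-2H-chromen-6-yl)acetate | CCOC(=O)Cc1cc2C=CC(C)(C)Oc2cc1OC | intermediate
6 | lithium 2-(7-methoxy-2,2-dimethyl-2H-chromen-6-yl)acetate (formed in the flask) | [Li+].[O-]C(=O)Cc1cc2C=CC(C)(C)Oc2cc1OC | intermediate
7 | 2-(7-methoxy-2,2-dimethyl-2H-chromen-6-yl)acetic acid | OC(=O)Cc1cc2C=CC(C)(C)Oc2cc1OC | intermediate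
8 | (R)-4-benzyl-2-oxazolidinone | O=C1N[C@H](Cc2ccccc2)CO1 | starting material
9 | 2-(7-methoxy-2,2-dimethyl-2H-chromen-6-yl)acetic pivalic anhydride (formed in the flask) | CC(C)(C)C(=O)OC(=O)Cc1cc2C=CC(C)(C)Oc2cc1OC | intermediate
10 | (R)-4-benzyl-3-[2-(7-methoxy-2,2-dimethyl-2H-chromen-6-yl)acetyl]oxazolidin-2-one | O=C1OC[C@@H](Cc2ccccc2)N1C(=O)Cc1cc2C=CC(C)(C)Oc2cc1OC | intermediate
11 | sodium Z-enolate of imide 10 (formed in the flask) | [Na+].[O-]/C(=C\c1cc2C=CC(C)(C)Oc2cc1OC)N1[C@H](Cc2ccccc2)COC1=O | intermediate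
12 | (R)-4-benzyl-3-[(S)-2-(7-methoxy-2,2-dimethyl-2H-chromen-6-yl)-3-(triisopropylsilyloxy)propanoyl]oxazolidin-2-one | CC(C)[Si](C(C)C)(C(C)C)OC[C@H](c1cc2C=CC(C)(C)Oc2cc1OC)C(=O)N1[C@H](Cc2ccccc2)COC1=O | intermediate
13 | (R)-2-(7-methoxy-2,2-dimethyl-2H-chromen-6-yl)-3-(triisopropylsilyloxy)propan-1-ol | CC(C)[Si](C(C)C)(C(C)C)OC[C@H](c1cc2C=CC(C)(C)Oc2cc1OC)CO | intermediate
14 | (S)-2-(7-methoxy-2,2-dimethyl-2H-chromen-6-yl)-3-(triisopropylsilyloxy)propanal | CC(C)[Si](C(C)C)(C(C)C)OC[C@H](c1cc2C=CC(C)(C)Oc2cc1OC)C=O | intermediate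
15 | 2,2,6-trimethyl-4H-1,3-dioxin-4-one | CC1=CC(=O)OC(C)(C)O1 | starting material
16 | lithium dienolate of 15 (formed in the flask) | [Li+].C=C1C=C([O-])OC(C)(C)O1 | intermediate
17 | 2,2-dimethyl-6-(2-oxopropyl)-4H-1,3-dioxin-4-one | CC(=O)CC1=CC(=O)OC(C)(C)O1 | intermediate
18 | dilithium dianion of 17 (formed in the flask) | [Li+].[Li+].C=C([O-])C=C1C=C([O-])OC(C)(C)O1 | intermediate
19 | 6-[(5S)-4-hydroxy-5-(7-methoxy-2,2-dimethyl-2H-chromen-6-yl)-2-oxo-6-(triisopropylsilyloxy)hexyl]-2,2-dimethyl-4H-1,3-dioxin-4-one (both C4 epimers) | CC(C)[Si](C(C)C)(C(C)C)OC[C@H](c1cc2C=CC(C)(C)Oc2cc1OC)C(O)CC(=O)CC1=CC(=O)OC(C)(C)O1 | intermediate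
20 | 6-[(5S)-5-(7-methoxy-2,2-dimethyl-2H-chromen-6-yl)-2,4-dioxo-6-(triisopropylsilyloxy)hexyl]-2,2-dimethyl-4H-1,3-dioxin-4-one | CC(C)[Si](C(C)C)(C(C)C)OC[C@H](c1cc2C=CC(C)(C)Oc2cc1OC)C(=O)CC(=O)CC1=CC(=O)OC(C)(C)O1 | intermediate
21 | (S)-acylketene from 20 (formed in the flask) | CC(C)[Si](C(C)C)(C(C)C)OC[C@H](c1cc2C=CC(C)(C)Oc2cc1OC)C(=O)CC(=O)CC(=O)C=C=O | intermediate
22 | methyl (8S)-8-(7-methoxy-2,2-dimethyl-2H-chromen-6-yl)-3,5,7-trioxo-9-(triisopropylsilyloxy)nonanoate (formed in the flask) | CC(C)[Si](C(C)C)(C(C)C)OC[C@H](c1cc2C=CC(C)(C)Oc2cc1OC)C(=O)CC(=O)CC(=O)CC(=O)OC | intermediate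
23 | (S)-2-(7-methoxy-2,2-dimethyl-2H-chromen-6-yl)-3-(triisopropylsilyloxy)-1-(2,4,6-trihydroxyphenyl)propan-1-one | CC(C)[Si](C(C)C)(C(C)C)OC[C@H](c1cc2C=CC(C)(C)Oc2cc1OC)C(=O)c1c(O)cc(O)cc1O | intermediate
24 | (S)-3-hydroxy-2-(7-methoxy-2,2-dimethyl-2H-chromen-6-yl)-1-(2,4,6-trihydroxyphenyl)propan-1-one | OC[C@H](c1cc2C=CC(C)(C)Oc2cc1OC)C(=O)c1c(O)cc(O)cc1O | intermediate
25 | oxyphosphonium phenoxide zwitterion of 24 (formed in the flask) | c1ccccc1[P+](c1ccccc1)(c1ccccc1)OC[C@H](c1cc2C=CC(C)(C)Oc2cc1OC)C(=O)c1c(O)cc(O)cc1[O-] | intermediate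
26 | (S)-5,7-dihydroxy-3-(7-methoxy-2,2-dimethyl-2H-chromen-6-yl)chroman-4-one | Oc1cc(O)c2c(c1)OC[C@H](c1cc3C=CC(C)(C)Oc3cc1OC)C2=O | intermediate
27 | (S)-5-hydroxy-7-methoxy-3-(7-methoxy-2,2-dimethyl-2H-chromen-6-yl)chroman-4-one | COc1cc(O)c2c(c1)OC[C@H](c1cc3c(cc1OC)OC(C)(C)C=C3)C2=O | target

**Step count**

Total: 14 steps. Longest linear sequence: 13 steps (steps 1–7 and 9–14); step 8 is a one-step branch.

**Steps most likely to fail, with fallbacks**

Step 11. The folding may take the aldol course (C8 onto C4), or C3 may epimerise by enolisation, with loss of silanol by β-elimination, while the polyanion is held in methoxide. The fallback sets out from aldehyde 14 and comes back at 23; it brings ring A in as intact phloroglucinol instead of folding it. 1,3,5-Tris(methoxymethoxy)benzene is lithiated with n-BuLi (THF, 0 °C) to 2,4,6-tris(methoxymethoxy)phenyllithium F1. This is added at −78 °C to 14 to give the carbinol (2S)-2-Ar-3-(triisopropylsilyloxy)-1-[2,4,6-tris(methoxymethoxy)phenyl]propan-1-ol F2. Dess–Martin oxidation gives the ketone (S)-2-Ar-3-(triisopropylsilyloxy)-1-[2,4,6-tris(methoxymethoxy)phenyl]propan-1-one F3. The three aryl methoxymethyl ethers are then removed with Me3SiOTf/2,2′-bipyridyl followed by water, conditions chosen to spare the chromene and the silyl ether, to return 23.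

Step 7. Enolisation of the α-aryl aldehyde during oxidation, work-up or the first moments of step 9 would erode the enantiomeric purity, and β-elimination of silanol would destroy the stereocentre. The fallback sets out from imide 12 and comes back at 20; it keeps C4 at the acid oxidation level, so that no aldehyde is handled. LiOH/H2O2 (THF/H2O, 0 °C) cleaves the auxiliary to give (S)-2-Ar-3-(triisopropylsilyloxy)propanoic acid F4. Carbonyldiimidazole converts it into the acyl imidazolide (S)-2-Ar-1-(imidazol-1-yl)-3-(triisopropylsilyloxy)propan-1-one F5. This C-acylates the terminal carbon of dianion 18 (THF, −78 °C, inverse addition to excess dianion) to give 20 directly, a Claisen-type acylation in place of aldol addition and oxidation. Here the dianion must capture the acyl imidazolide faster than it deprotonates it.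

Step 5. The very reactive chloromethyl ether may alkylate the enolate on oxygen or with insufficient facial discrimination. The fallback sets out from bromide 4 and comes back at alcohol 13; enzymatic desymmetrisation replaces the auxiliary. Pd-catalysed arylation of diethyl malonate with 4 (Pd(dba)2, P(t-Bu)3, K3PO4, PhMe, 70 °C) gives diethyl 2-Ar-malonate F6. LiAlH4 reduces it to the prochiral 2-Ar-propane-1,3-diol F7. Lipase-catalysed mono-acetylation with vinyl acetate, the enzyme being selected by a screen for the required sense, gives (S)-3-hydroxy-2-Ar-propyl acetate F8. i-Pr3SiCl/imidazole gives (R)-2-Ar-3-(triisopropylsilyloxy)propyl acetate F9, and K2CO3/MeOH removes the acetate to return 13.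

**Further compounds**

F1 | step 11 | 2,4,6-tris(methoxymethoxy)phenyllithium | [Li]c1c(OCOC)cc(OCOC)cc1OCOC
F2 | step 11 | (2S)-2-(7-methoxy-2,2-dimethyl-2H-chromen-6-yl)-3-(triisopropylsilyloxy)-1-[2,4,6-tris(methoxymethoxy)phenyl]propan-1-ol (both carbinol epimers) | CC(C)[Si](C(C)C)(C(C)C)OC[C@H](c1cc2C=CC(C)(C)Oc2cc1OC)C(O)c1c(OCOC)cc(OCOC)cc1OCOC
F3 | step 11 | (S)-2-(7-methoxy-2,2-dimethyl-2H-chromen-6-yl)-3-(triisopropylsilyloxy)-1-[2,4,6-tris(methoxymethoxy)phenyl]propan-1-one | CC(C)[Si](C(C)C)(C(C)C)OC[C@H](c1cc2C=CC(C)(C)Oc2cc1OC)C(=O)c1c(OCOC)cc(OCOC)cc1OCOC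
F4 | step 7 | (S)-2-(7-methoxy-2,2-dimethyl-2H-chromen-6-yl)-3-(triisopropylsilyloxy)propanoic acid | CC(C)[Si](C(C)C)(C(C)C)OC[C@H](c1cc2C=CC(C)(C)Oc2cc1OC)C(=O)O
F5 | step 7 | (S)-1-(imidazol-1-yl)-2-(7-methoxy-2,2-dimethyl-2H-chromen-6-yl)-3-(triisopropylsilyloxy)propan-1-one | CC(C)[Si](C(C)C)(C(C)C)OC[C@H](c1cc2C=CC(C)(C)Oc2cc1OC)C(=O)n1ccnc1
F6 | step 5 | diethyl 2-(7-methoxy-2,2-dimethyl-2H-chromen-6-yl)malonate | CCOC(=O)C(C(=O)OCC)c1cc2C=CC(C)(C)Oc2cc1OC
F7 | step 5 | 2-(7-methoxy-2,2-dimethyl-2H-chromen-6-yl)propane-1,3-diol | OCC(CO)c1cc2C=CC(C)(C)Oc2cc1OC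
F8 | step 5 | (S)-3-hydroxy-2-(7-methoxy-2,2-dimethyl-2H-chromen-6-yl)propyl acetate | OC[C@H](c1cc2C=CC(C)(C)Oc2cc1OC)COC(C)=O
F9 | step 5 | (R)-2-(7-methoxy-2,2-dimethyl-2H-chromen-6-yl)-3-(triisopropylsilyloxy)propyl acetate | CC(C)[Si](C(C)C)(C(C)C)OC[C@H](c1cc2C=CC(C)(C)Oc2cc1OC)COC(C)=O
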